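**Assumption:** (S)-but-3-yn-2-ol and (R)-2-methylbutanoic acid are bought as single enantiomers; bicyclic compounds are numbered as 1H-indenes (C-1 to C-3 in ring B, C-3a/C-7a at the fusion, C-4 to C-7 in ring A).

## Retrosynthetic overview

1. Target ⇒ bicyclic enone: each 2-methylbutanoate goes on right after its oxygen is installed (one equivalent of acid per step); the C-1 oxygen comes from enolate oxidation beside the C-2 ketone, the C-6 oxygen from allylic oxidation beside the C-7 methylidene.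
2. Bicyclic enone ⇒ acyclic 2-bromo-1,7-diene + CO: one palladium cascade closes ring A (six-membered, C-7/C-7a bond, 6-exo) and then ring B (five-membered, C-1/C-2 and C-2/C-3 bonds through CO, 5-exo). The methylidene, the ketone and the (E)-ethylidene all come out of this step.
3. Cascade substrate ⇒ α-branched aldehyde: esterification with the (Z)-enoic acid, hydroxyl-directed epoxidation (oxirane ring made before the carbocycles), catalytic asymmetric 2-bromoallylation. No protecting groups are used.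
4. Aldehyde ⇒ dienyl 3-methylbut-3-enoate: an Ireland–Claisen rearrangement sets the two adjacent carbon stereocentres by chirality transfer from a dienol made from a chiral butynol.

## Route

Step 1
Reactants: 1 (S)-but-3-yn-2-ol; 2 vinyl bromide (bromoethene)
Product: 3 (S)-hex-5-en-3-yn-2-ol
Conditions: Pd(PPh3)4 (2 mol%), CuI (4 mol%), Et2NH, THF, 0 °C → rt
Reagents that add atoms: none
Why: Sonogashira coupling joins the terminal alkyne to the vinyl bromide and does not touch the carbinol stereocentre.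

Step 2
Reactants: 3 (S)-hex-5-en-3-yn-2-ol
Product: 4 (2S,3E)-hexa-3,5-dien-2-ol
Conditions: NaAlH2(OCH2CH2OMe)2, THF, 0 °C → rt; H2O
Reagents that add atoms: none
Why: Alkoxide-directed trans-hydroalumination of the propargylic alcohol gives only the (E)-alkene, so the enyne becomes the (E)-diene with the (S)-carbinol intact.

Step 3
Reactants: 4 (2S,3E)-hexa-3,5-dien-2-ol; 5 3-methylbut-3-enoic acid
Product: 6 (2S,3E)-hexa-3,5-dien-2-yl 3-methylbut-3-enoate
Conditions: DCC, DMAP (5 mol%), CH2Cl2, 0 °C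
Reagents that add atoms: none
Why: Steglich esterification at 0 °C acylates the dienyl carbinol without ionising it and without moving the β,γ-double bond of the acid into conjugation.

Step 4
Reactants: 6 (2S,3E)-hexa-3,5-dien-2-yl 3-methylbut-3-enoate
Product: 9 (2S,3R,4E)-3-ethenyl-2-(prop-1-en-2-yl)hex-4-en-1-ol, via silyl ketene acetal 7 (not isolated), via trimethylsilyl ester 8 (not isolated)
Conditions: LiN(iPr)2, THF, −78 °C; Me3SiCl, Et3N, −78 °C → rt; then LiAlH4, 0 °C; H2O
Reagents that add atoms: none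
Why: Ireland–Claisen rearrangement: kinetic deprotonation in THF gives the ketene acetal with isopropenyl cis to the allylic oxygen, and the chair transition state with the carbinol methyl equatorial transfers the (S)-centre to the new (2S,3R) pair and forms the (E)-propenyl group; LiAlH4 then reduces the silyl ester in the same flask.

Step 5
Reactants: 9 (2S,3R,4E)-3-ethenyl-2-(prop-1-en-2-yl)hex-4-en-1-ol
Product: 10 (2S,3R,4E)-3-ethenyl-2-(prop-1-en-2-yl)hex-4-enal
Conditions: Dess–Martin periodinane, CH2Cl2, 0 °C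
Reagents that add atoms: none
Why: Dess–Martin oxidation is neutral and fast, so the α-stereocentre of this β,γ-unsaturated aldehyde is neither epimerised nor drawn into conjugation.

Step 6
Reactants: 10 (2S,3R,4E)-3-ethenyl-2-(prop-1-en-2-yl)hex-4-enal; 11 2,3-dibromoprop-1-ene
Product: 12 (4R,5S,6R,7E)-2-bromo-6-ethenyl-5-(prop-1-en-2-yl)nona-1,7-dien-4-ol
Conditions: CrCl2 (10 mol%), chiral sulfonamide–oxazoline ligand (11 mol%), Et3N (20 mol%), Mn, Zr(C5H5)2Cl2, LiCl, MeCN, rt; aq. work-up
Reagents that add atoms: none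
Why: Catalytic asymmetric Nozaki–Hiyama–Kishi-type 2-bromoallylation under neutral conditions; the (4R)-carbinol is set by the chiral ligand on the CrCl2-derived catalyst (ligand enantiomer chosen accordingly) rather than by the ambiguous Felkin bias of the aldehyde, and the alkenyl bromide survives because no nickel is present.

Step 7
Reactants: 12 (4R,5S,6R,7E)-2-bromo-6-ethenyl-5-(prop-1-en-2-yl)nona-1,7-dien-4-ol
Product: 13 (4R,5R,6R,7E)-2-bromo-6-ethenyl-5-[(2R)-2-methyloxiran-2-yl]nona-1,7-dien-4-ol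
Conditions: VO(OiPr)3 (2 mol%), chiral bishydroxamic acid ligand (4 mol%), cumene hydroperoxide, toluene, 0 °C
Reagents that add atoms: cumene hydroperoxide, CC(C)(OO)c1ccccc1
Why: Hydroxyl-directed vanadium-catalysed epoxidation of a homoallylic alcohol reacts at the electron-rich isopropenyl group two carbons from the OH (the bromoalkene is electron-poor, the other alkenes are further away); a chair-like vanadate transition state with both chain branches equatorial and the =CH2 terminus pseudo-equatorial, reinforced by the matched ligand enantiomer, gives the (2R)-oxirane.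

Step 8
Reactants: 14 propyne
Product: 16 (2Z)-3-methylpent-2-enoic acid, via alkenylcopper 15 (not isolated)
Conditions: EtMgBr, CuBr·SMe2, Et2O/Me2S, −45 °C; propyne, −25 °C; CO2, P(OEt)3 (cat.), HMPA, −40 °C → rt; aq. HCl
Reagents that add atoms: ethylmagnesium bromide, CC[Mg]Br; carbon dioxide, O=C=O
Why: Normant carbocupration adds ethyl and copper syn across propyne (ethyl to the internal carbon), and carboxylation with retention then gives only the (Z)-acid.

Step 9
Reactants: 13 (4R,5R,6R,7E)-2-bromo-6-ethenyl-5-[(2R)-2-methyloxiran-2-yl]nona-1,7-dien-4-ol; 16 (2Z)-3-methylpent-2-enoic acid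
Product: 17 (4R,5R,6R,7E)-2-bromo-6-ethenyl-5-[(2R)-2-methyloxiran-2-yl]nona-1,7-dien-4-yl (2Z)-3-methylpent-2-enoate
Conditions: DCC, DMAP (20 mol%), CH2Cl2, 0 °C → rt
Reagents that add atoms: none
Why: Steglich esterification acylates the secondary alcohol with retention; with catalytic DMAP at low temperature the (Z)-enoate geometry and the epoxide are kept.

Step 10
Reactants: 17 (4R,5R,6R,7E)-2-bromo-6-ethenyl-5-[(2R)-2-methyloxiran-2-yl]nona-1,7-dien-4-yl (2Z)-3-methylpent-2-enoate
Product: 18 (3E,3aS,4R,5R,7aS)-3-ethylidene-7-methylidene-4-[(2R)-2-methyloxiran-2-yl]-2-oxooctahydro-1H-inden-5-yl (2Z)-3-methylpent-2-enoate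
Conditions: Pd(OAc)2 (10 mol%), PPh3 (30 mol%), K2CO3, CO (1 atm), MeCN, 70 °C
Reagents that add atoms: carbon monoxide, [C-]#[O+]
Why: Proposed new method: zerovalent palladium inserts into the C–Br bond; the alkenyl–palladium adds 6-exo to the terminal ethenyl group through a chair with the ester, oxiranyl and propenyl groups equatorial, which sets C-7a trans to C-3a; CO inserts into the primary alkyl–palladium (held as a chelate by the neighbouring propenyl group, which slows β-hydride loss); the acyl–palladium adds 5-exo to the (E)-propenyl group and syn β-hydride elimination releases the (E)-ethylidene enone, while CO insertion at the alkenyl–palladium stage is reversible and unproductive because only a 7-exo acylpalladation is open to it; the closest known reactions are Negishi-type cyclic carbopalladation–acylpalladation cascades and the Oppolzer palladium-ene/carbonylation sequence, in which alkyl–palladium species bearing β-hydrogens are captured by CO at 1 atm.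

Step 11
Reactants: 18 (3E,3aS,4R,5R,7aS)-3-ethylidene-7-methylidene-4-[(2R)-2-methyloxiran-2-yl]-2-oxooctahydro-1H-inden-5-yl (2Z)-3-methylpent-2-enoate
Product: 19 (1R,3E,3aS,4R,5R,7aS)-3-ethylidene-1-hydroxy-7-methylidene-4-[(2R)-2-methyloxiran-2-yl]-2-oxooctahydro-1H-inden-5-yl (2Z)-3-methylpent-2-enoate
Conditions: KN(SiMe3)2 (1.05 equiv), THF, −78 °C; 2-(phenylsulfonyl)-3-phenyloxaziridine, −78 °C; aq. NH4Cl
Reagents that add atoms: 2-(phenylsulfonyl)-3-phenyloxaziridine, O=S(=O)(N1OC1c1ccccc1)c1ccccc1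
Why: Davis enolate oxidation: the only α-hydrogens are at C-1 (C-3 has none), and the oxaziridine is expected to approach the enolate anti to the axial H-7a, staggered between the C-7a/C-3a and C-7a/C-7 bonds (torsional control), giving the (1R)-alcohol.

Step 12
Reactants: 19 (1R,3E,3aS,4R,5R,7aS)-3-ethylidene-1-hydroxy-7-methylidene-4-[(2R)-2-methyloxiran-2-yl]-2-oxooctahydro-1H-inden-5-yl (2Z)-3-methylpent-2-enoate; 20 (R)-2-methylbutanoic acid
Product: 21 (1R,3E,3aS,4R,5R,7aS)-3-ethylidene-7-methylidene-1-{[(2R)-2-methylbutanoyl]oxy}-4-[(2R)-2-methyloxiran-2-yl]-2-oxooctahydro-1H-inden-5-yl (2Z)-3-methylpent-2-enoate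
Conditions: DCC (1.2 equiv), DMAP (10 mol%), CH2Cl2, −20 → 0 °C
Reagents that add atoms: none
Why: Steglich esterification acylates the only free hydroxyl with retention at C-1, and capping the α-ketol now keeps it from being oxidised to the 1,2-dione or epimerised in the allylic oxidation that follows.

Step 13
Reactants: 21 (1R,3E,3aS,4R,5R,7aS)-3-ethylidene-7-methylidene-1-{[(2R)-2-methylbutanoyl]oxy}-4-[(2R)-2-methyloxiran-2-yl]-2-oxooctahydro-1H-inden-5-yl (2Z)-3-methylpent-2-enoate
Product: 22 (1R,3E,3aS,4R,5S,6R,7aS)-3-ethylidene-6-hydroxy-7-methylidene-1-{[(2R)-2-methylbutanoyl]oxy}-4-[(2R)-2-methyloxiran-2-yl]-2-oxooctahydro-1H-inden-5-yl (2Z)-3-methylpent-2-enoate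
Conditions: SeO2 (30 mol%), t-BuOOH, CH2Cl2, 0 °C → rt
Reagents that add atoms: tert-butyl hydroperoxide, CC(C)(C)OO
Why: Sharpless SeO2/t-BuOOH allylic oxidation (ene reaction, then [2,3]-shift, the oxygen being passed on from the hydroperoxide through SeO2): on the electron-rich 1,1-disubstituted alkene the ring CH2 (C-6) reacts in preference to the methine C-7a, the axial hydrogen is removed and oxygen returns on the same face, giving the axial (6R)-alcohol with the methylidene restored; the enone and enoate alkenes are too electron-poor to compete.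

Step 14
Reactants: 22 (1R,3E,3aS,4R,5S,6R,7aS)-3-ethylidene-6-hydroxy-7-methylidene-1-{[(2R)-2-methylbutanoyl]oxy}-4-[(2R)-2-methyloxiran-2-yl]-2-oxooctahydro-1H-inden-5-yl (2Z)-3-methylpent-2-enoate; 20 (R)-2-methylbutanoic acid
Product: 23 (1R,3E,3aS,4R,5S,6R,7aS)-3-ethylidene-7-methylidene-1,6-bis{[(2R)-2-methylbutanoyl]oxy}-4-[(2R)-2-methyloxiran-2-yl]-2-oxooctahydro-1H-inden-5-yl (2Z)-3-methylpent-2-enoate (CNP0274886.3)
Conditions: DCC (1.5 equiv), DMAP (30 mol%), CH2Cl2, 0 °C → rt
Reagents that add atoms: none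
Why: Steglich esterification acylates the remaining axial allylic alcohol with retention at C-6, and the low temperature limits racemisation of the acid and acyl migration from O-5.

## Compound list

1 | (S)-but-3-yn-2-ol | C#C[C@H](C)O | starting material
2 | vinyl bromide | C=CBr | starting material
3 | (S)-hex-5-en-3-yn-2-ol | C=CC#C[C@H](C)O | intermediate
4 | (2S,3E)-hexa-3,5-dien-2-ol | C=C/C=C/[C@H](C)O | intermediate
5 | 3-methylbut-3-enoic acid | C=C(C)CC(=O)O | starting material
6 | (2S,3E)-hexa-3,5-dien-2-yl 3-methylbut-3-enoate | C=C/C=C/[C@H](C)OC(=O)CC(C)=C | intermediate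
7 | (1E)-1-{[(2S,3E)-hexa-3,5-dien-2-yl]oxy}-3-methyl-1-[(trimethylsilyl)oxy]buta-1,3-diene (silyl ketene acetal) | C=C/C=C/[C@H](C)O/C(O[Si](C)(C)C)=C\C(C)=C | intermediate
8 | trimethylsilyl (2S,3R,4E)-3-ethenyl-2-(prop-1-en-2-yl)hex-4-enoate | C=C[C@H](/C=C/C)[C@@H](C(C)=C)C(=O)O[Si](C)(C)C | intermediate
9 | (2S,3R,4E)-3-ethenyl-2-(prop-1-en-2-yl)hex-4-en-1-ol | C=C[C@H](/C=C/C)[C@@H](C(C)=C)CO | intermediate
10 | (2S,3R,4E)-3-ethenyl-2-(prop-1-en-2-yl)hex-4-enal | C=C[C@H](/C=C/C)[C@@H](C(C)=C)C=O | intermediate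
11 | 2,3-dibromoprop-1-ene | C=C(Br)CBr | starting material
12 | (4R,5S,6R,7E)-2-bromo-6-ethenyl-5-(prop-1-en-2-yl)nona-1,7-dien-4-ol | C=C[C@H](/C=C/C)[C@@H](C(C)=C)[C@H](O)CC(Br)=C | intermediate
13 | (4R,5R,6R,7E)-2-bromo-6-ethenyl-5-[(2R)-2-methyloxiran-2-yl]nona-1,7-dien-4-ol | C=C[C@H](/C=C/C)[C@@H]([C@]1(C)CO1)[C@H](O)CC(Br)=C | intermediate
14 | propyne | CC#C | starting material
15 | [(1Z)-2-methylbut-1-en-1-yl]copper | CC/C(C)=C\[Cu] | intermediate
16 | (2Z)-3-methylpent-2-enoic acid | CC/C(C)=C\C(=O)O | intermediate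
17 | (4R,5R,6R,7E)-2-bromo-6-ethenyl-5-[(2R)-2-methyloxiran-2-yl]nona-1,7-dien-4-yl (2Z)-3-methylpent-2-enoate | C=C[C@H](/C=C/C)[C@@H]([C@]1(C)CO1)[C@H](OC(=O)/C=C(/C)CC)CC(Br)=C | intermediate
18 | (3E,3aS,4R,5R,7aS)-3-ethylidene-7-methylidene-4-[(2R)-2-methyloxiran-2-yl]-2-oxooctahydro-1H-inden-5-yl (2Z)-3-methylpent-2-enoate | C=C1[C@@H]2[C@H](/C(=C\C)C(=O)C2)[C@@H]([C@]2(C)CO2)[C@H](OC(=O)/C=C(/C)CC)C1 | intermediate
19 | (1R,3E,3aS,4R,5R,7aS)-3-ethylidene-1-hydroxy-7-methylidene-4-[(2R)-2-methyloxiran-2-yl]-2-oxooctahydro-1H-inden-5-yl (2Z)-3-methylpent-2-enoate | C=C1[C@@H]2[C@H](/C(=C\C)C(=O)[C@@H]2O)[C@@H]([C@]2(C)CO2)[C@H](OC(=O)/C=C(/C)CC)C1 | intermediate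
20 | (R)-2-methylbutanoic acid | CC[C@@H](C)C(=O)O | starting material
21 | (1R,3E,3aS,4R,5R,7aS)-3-ethylidene-7-methylidene-1-{[(2R)-2-methylbutanoyl]oxy}-4-[(2R)-2-methyloxiran-2-yl]-2-oxooctahydro-1H-inden-5-yl (2Z)-3-methylpent-2-enoate | C=C1[C@@H]2[C@H](/C(=C\C)C(=O)[C@@H]2OC(=O)[C@H](C)CC)[C@@H]([C@]2(C)CO2)[C@H](OC(=O)/C=C(/C)CC)C1 | intermediate
22 | (1R,3E,3aS,4R,5S,6R,7aS)-3-ethylidene-6-hydroxy-7-methylidene-1-{[(2R)-2-methylbutanoyl]oxy}-4-[(2R)-2-methyloxiran-2-yl]-2-oxooctahydro-1H-inden-5-yl (2Z)-3-methylpent-2-enoate | C=C1[C@@H]2[C@H](/C(=C\C)C(=O)[C@@H]2OC(=O)[C@H](C)CC)[C@@H]([C@]2(C)CO2)[C@H](OC(=O)/C=C(/C)CC)[C@@H]1O | intermediate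
23 | (1R,3E,3aS,4R,5S,6R,7aS)-3-ethylidene-7-methylidene-1,6-bis{[(2R)-2-methylbutanoyl]oxy}-4-[(2R)-2-methyloxiran-2-yl]-2-oxooctahydro-1H-inden-5-yl (2Z)-3-methylpent-2-enoate | C=C1[C@@H]2[C@H](/C(=C\C)C(=O)[C@@H]2OC(=O)[C@H](C)CC)[C@@H]([C@]2(C)CO2)[C@H](OC(=O)/C=C(/C)CC)[C@@H]1OC(=O)[C@H](C)CC | target

## Step count and risks

Total steps: 14. Longest linear sequence: 13 (steps 1–7 and 9–14; step 8 is the side branch).

The three steps judged most likely to fail:

**Step 7 (epoxidation).** The risk is the facial selectivity at the isopropenyl group of an acyclic substrate that carries three other alkenes. The fallback sets out from 12 and comes back at 13. Boc2O/DMAP gives the tert-butyl carbonate F1. IBr in toluene at −85 °C then closes the cyclic iodocarbonate F2 through a chair with both chain branches and the CH2I group equatorial, so the tertiary C–O centre is fixed by 1,3-induction from the carbinol without a chiral catalyst. K2CO3 in MeOH cleaves the carbonate, and the freed tertiary alkoxide displaces iodide to give epoxy alcohol 13.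

**Step 10 (cascade).** The risk is that β-hydride loss from the primary alkyl–palladium gives the plain Heck diene before CO is captured, or that CO slows the first ring closure. The fallback sets out from 17 and comes back at 18, and forms both rings by a radical chain in which the C-1 centre has no elimination pathway. (Me3Si)3SiH, AIBN and CO (80 atm) in benzene at 80 °C give the saturated 3-ethyl ketone F3 by alkenyl-radical 6-exo closure, CO capture, acyl-radical 5-exo closure and hydrogen transfer. Me3SiCl/Et3N in DMF at 80 °C gives the more substituted trimethylsilyl enol ether F4. PhSeCl at −78 °C enters at C-3 anti to H-3a and gives the α-phenylselanyl ketone F5. H2O2/pyridine gives the selenoxide F6, which is not isolated; its syn-elimination can only reach the side-chain CH2 and returns 18 (any Z isomer is separated).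

**Step 11 (C-1 hydroxylation).** The risk is that the oxaziridine enters from the face of H-7a instead of the face predicted by torsional control. The fallback sets out from 18 and comes back at 21. The same enolate oxidation then delivers the (1S)-alcohol F7. Mitsunobu esterification of this activated α-keto carbinol with 20 (PPh3, DIAD, toluene, 0 °C) inverts C-1 and gives the (1R)-2-methylbutanoate 21 directly, so the separate acylation of step 12 is replaced by an invertive one.

## Further compounds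

F1 | step 7 | (4R,5S,6R,7E)-2-bromo-6-ethenyl-5-(prop-1-en-2-yl)nona-1,7-dien-4-yl tert-butyl carbonate | C=C[C@H](/C=C/C)[C@@H](C(C)=C)[C@H](OC(=O)OC(C)(C)C)CC(Br)=C
F2 | step 7 | (4R,5R,6R)-6-(2-bromoprop-2-en-1-yl)-5-[(3R,4E)-hexa-1,4-dien-3-yl]-4-(iodomethyl)-4-methyl-1,3-dioxan-2-one | C=C[C@H](/C=C/C)[C@H]1[C@](C)(CI)OC(=O)O[C@@H]1CC(Br)=C
F3 | step 10 | (3aS,4R,5R,7aS)-3-ethyl-7-methylidene-4-[(2R)-2-methyloxiran-2-yl]-2-oxooctahydro-1H-inden-5-yl (2Z)-3-methylpent-2-enoate, C-3 epimers | C=C1[C@@H]2[C@H](C(CC)C(=O)C2)[C@@H]([C@]2(C)CO2)[C@H](OC(=O)/C=C(/C)CC)C1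
F4 | step 10 | 3-ethyl-7-methylidene-4-[(2R)-2-methyloxiran-2-yl]-2-[(trimethylsilyl)oxy]-3a,4,5,6,7,7a-hexahydro-1H-inden-5-yl (2Z)-3-methylpent-2-enoate, ring stereocentres as in 18 | C=C1[C@@H]2[C@H](C(CC)=C(O[Si](C)(C)C)C2)[C@@H]([C@]2(C)CO2)[C@H](OC(=O)/C=C(/C)CC)C1
F5 | step 10 | 3-ethyl-7-methylidene-4-[(2R)-2-methyloxiran-2-yl]-2-oxo-3-(phenylselanyl)octahydro-1H-inden-5-yl (2Z)-3-methylpent-2-enoate, selenium trans to H-3a, other stereocentres as in 18 | C=C1[C@@H]2[C@H]([C@@](CC)([Se]c3ccccc3)C(=O)C2)[C@@H]([C@]2(C)CO2)[C@H](OC(=O)/C=C(/C)CC)C1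
F6 | step 10 | selenoxide of F5 (3-benzeneseleninyl ketone) | C=C1[C@@H]2[C@H]([C@@](CC)([Se](=O)c3ccccc3)C(=O)C2)[C@@H]([C@]2(C)CO2)[C@H](OC(=O)/C=C(/C)CC)C1
F7 | step 11 | (1S,3E,3aS,4R,5R,7aS)-3-ethylidene-1-hydroxy-7-methylidene-4-[(2R)-2-methyloxiran-2-yl]-2-oxooctahydro-1H-inden-5-yl (2Z)-3-methylpent-2-enoate | C=C1[C@@H]2[C@H](/C(=C\C)C(=O)[C@H]2O)[C@@H]([C@]2(C)CO2)[C@H](OC(=O)/C=C(/C)CC)C1
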